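A direct plan would alkylate methyl acetoacetate A2 with 1-bromodocosane A1 to methyl 2-acetyltetracosanoate A3, turn A3 by deacylative nitrosation into the α-oximino ester methyl 2-(hydroxyimino)tetracosanoate A4, and close the pyrrole by O-vinylation of A4 with vinyl acetate A5 under [Ir(cod)Cl]2. The resulting O-vinyl oxime methyl 2-[(ethenyloxy)imino]tetracosanoate A6 would then go on by a thermal [3,3] shift (C3–C4) and condensation at nitrogen (N1–C5).
Weak point 1, the O-vinylation/cascade ring closure: transfer vinylation of the oxime O–H of A4 by A5 would be without precedent, A5 could as well acetylate the oxime, and the ring would hang on four further unisolated events starting from A6 as an E/Z mixture. All the risk would sit in the last step.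
Weak point 2, the alkylation/nitrosation run-up from A1 and A2: two steps and a sacrificial acetyl group would be spent on the simple acyclic oxime A4, with dialkylation and waxy homologues to separate, and nothing of the ring built.
Weak point 3, the late closure at the heteroatom: the N1–C5 bond would form through an α-imino ester aldehyde that is prone to hydrolysis and oligomerisation at 100 °C.

**Retrosynthetic overview**
The pyrrole is cut at two carbon–carbon bonds, C2–C3 and C4–C5. The N1–C2(CO2Me) unit with the unsubstituted C5 is methyl isocyanoacetate, and the C3(henicosyl)=C4(H) edge is the terminal alkyne tricos-1-yne.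
One silver-catalysed formal [3+2] cycloaddition closes the only ring, directly as the aromatic ring, with no leaving group and no N–C bond to make.
The alkyne comes in two steps from 1-docosanol (oxidation, one-carbon homologation).
The design needs no oxime, no vinyl transfer and no sacrificial acetyl group; the risk sits in one catalytic step with close precedent, fed by a two-step hydrocarbon precursor.

Key step: step 3

Remark: the target has no stereocentre, so nothing has to be set. The silver-bound intermediates of step 3 are listed in their protonated, metal-free forms.

**Step 1**
Reactants: 1 1-docosanol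
Product: 2 docosanal
Conditions: TEMPO (10 mol %), PhI(OAc)2 (1.1 equiv), CH2Cl2, 35 °C
Reagents that add atoms: none
Why: TEMPO-catalysed (oxoammonium) oxidation of a primary alcohol should stop at the aldehyde under anhydrous conditions, and the saturated chain offers no other reactive site.

**Step 2**
Reactants: 2 docosanal; 3 dimethyl (1-diazo-2-oxopropyl)phosphonate (1.3 equiv)
Product: 5 tricos-1-yne, via diazoalkene 4 (not isolated)
Conditions: K2CO3 (2.0 equiv), MeOH–THF (1:1), 0 °C → rt
Reagents that add atoms: none
Why: Seyferth–Gilbert homologation in the Ohira–Bestmann variant: methanolysis of 3 releases the dimethyl (diazomethyl)phosphonate anion, whose Horner–Wadsworth–Emmons-type addition/elimination on the aldehyde gives diazoalkene 4, which loses N2 and rearranges by a 1,2-hydride shift of the alkylidene carbene to the terminal alkyne, while the mild carbonate base limits aldol self-condensation and THF keeps the waxy aldehyde dissolved.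

**Step 3**
Reactants: 5 tricos-1-yne; 6 methyl isocyanoacetate (1.5 equiv, added over 2 h)
Product: 9 methyl 3-henicosyl-1H-pyrrole-2-carboxylate, via alkynyl imine 7 (not isolated), via 2H-pyrrole 8 (not isolated)
Conditions: Ag2CO3 (10 mol %), 1,4-dioxane, 80 °C, Ar
Reagents that add atoms: none
Why: Silver-catalysed formal [3+2] cycloaddition of an α-acidic isocyanide with an unactivated terminal alkyne; the closest known reaction type is the Ag2CO3-catalysed isocyanide–alkyne cycloaddition of aryl and alkyl acetylenes with isocyanoacetates to 2,3-disubstituted pyrroles. Ag2CO3 should convert 5 into its monovalent silver acetylide, and 1,1-insertion of the isocyanide carbon of 6 into the Ag–C bond forms C4–C5 (an imidoyl silver species, listed in protonated form as 7). The glycinate α-carbon, now a carbanion flanked by ester and imine, then attacks the internal alkyne carbon in a 5-endo-dig closure that forms C2–C3 and the ring (8 after protodemetalation). A prototropic shift from C2 to nitrogen aromatises 8 to 9 and returns the silver catalyst. No stereocentre is formed; the selectivity needed is regiochemical (henicosyl at C3, not C4), and it is secured because only the terminal alkyne carbon is metalated and must bond to the isocyanide carbon, leaving the substituted alkyne carbon for closure with C2. Slow addition of 6 should hold back its silver-catalysed self-condensation to an imidazole.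

**Compound list**
1 | 1-docosanol | CCCCCCCCCCCCCCCCCCCCCCO | starting material
2 | docosanal | CCCCCCCCCCCCCCCCCCCCCC=O | intermediate
3 | dimethyl (1-diazo-2-oxopropyl)phosphonate | CC(=O)C(=[N+]=[N-])P(=O)(OC)OC | starting material
4 | 1-diazotricos-1-ene (diazoalkene, not isolated) | CCCCCCCCCCCCCCCCCCCCCC=C=[N+]=[N-] | intermediate
5 | tricos-1-yne | CCCCCCCCCCCCCCCCCCCCCC#C | intermediate
6 | methyl isocyanoacetate | [C-]#[N+]CC(=O)OC | starting material
7 | methyl N-(tetracos-2-yn-1-ylidene)glycinate (alkynyl imine, protonated form of the imidoyl silver species, not isolated) | CCCCCCCCCCCCCCCCCCCCCC#CC=NCC(=O)OC | intermediate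
8 | methyl 3-henicosyl-2H-pyrrole-2-carboxylate (racemic, not isolated) | CCCCCCCCCCCCCCCCCCCCCC1=CC=NC1C(=O)OC | intermediate
9 | methyl 3-henicosyl-1H-pyrrole-2-carboxylate | CCCCCCCCCCCCCCCCCCCCCc1cc[nH]c1C(=O)OC | target

**Step count and risks**
Total step count: 3. Longest linear sequence: 3.

Steps most likely to fail, riskiest first:

Step 3 (silver-catalysed cycloaddition). The acetylide of a purely aliphatic, waxy alkyne may insert the isocyanide slowly, so that self-condensation of the isocyanoacetate consumes it before the ring forms. The fallback sets out from docosanal 2 and comes back to the route at the target 9. It keeps the C2–C3/C4–C5 disconnection but replaces the alkyne and the metal by a nitroalkene and a polar mechanism. Henry addition of nitromethane to 2 (catalytic Et3N, i-PrOH) should give racemic 1-nitrotricosan-2-ol F1. Acetylation (Ac2O, catalytic DMAP, CH2Cl2) should give 1-nitrotricosan-2-yl acetate F2. Treatment of F2 with methyl isocyanoacetate 6 and DBU (2.2 equiv) in THF should eliminate acetic acid to (E)-1-nitrotricos-1-ene F3 in the flask and carry it through the Barton–Zard sequence to 9: Michael addition of the isocyanoacetate carbanion at the henicosyl-bearing carbon, closure of the nitronate carbon on the isocyanide carbon, loss of nitrite and aromatisation.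

Step 2 (homologation to the alkyne). The enolisable long-chain aldehyde may undergo aldol self-condensation in basic methanol, or may react incompletely because it is poorly soluble there. The fallback sets out from docosanal 2 and comes back at tricos-1-yne 5 by a Corey–Fuchs sequence that avoids alkoxide and methanol. Dibromo-olefination with CBr4 and PPh3 in CH2Cl2 at 0 °C should give 1,1-dibromotricos-1-ene F4. Treatment with n-BuLi (2.2 equiv) in THF at –78 °C → rt, then water, should give 5 through bromine–lithium exchange, α-elimination and 1,2-hydride shift.

Step 1 (oxidation). Over-oxidation, or ester formation between unreacted alcohol and the aldehyde through the hemiacetal, could lower the yield, and the poor solubility of the C22 alcohol could leave conversion incomplete. The fallback sets out from 1-docosanol 1 and comes back at docosanal 2 without an oxidant acting on the free alcohol. Sulfonylation (TsCl, pyridine, CHCl3) should give docosyl 4-methylbenzenesulfonate F5. Kornblum oxidation (DMSO, NaHCO3, 150 °C, short reaction time) should then give 2 through the alkoxysulfonium salt.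

**Further compounds**
F1 | step 3 | 1-nitrotricosan-2-ol (racemic) | CCCCCCCCCCCCCCCCCCCCCC(O)C[N+](=O)[O-]
F2 | step 3 | 1-nitrotricosan-2-yl acetate (racemic) | CCCCCCCCCCCCCCCCCCCCCC(OC(C)=O)C[N+](=O)[O-]
F3 | step 3 | (E)-1-nitrotricos-1-ene | CCCCCCCCCCCCCCCCCCCCC/C=C/[N+](=O)[O-]
F4 | step 2 | 1,1-dibromotricos-1-ene | CCCCCCCCCCCCCCCCCCCCCC=C(Br)Br
F5 | step 1 | docosyl 4-methylbenzenesulfonate | CCCCCCCCCCCCCCCCCCCCCCOS(=O)(=O)c1ccc(C)cc1
A1 | direct plan | 1-bromodocosane | CCCCCCCCCCCCCCCCCCCCCCBr
A2 | direct plan | methyl acetoacetate | CC(=O)CC(=O)OC
A3 | direct plan | methyl 2-acetyltetracosanoate (racemic) | CCCCCCCCCCCCCCCCCCCCCCC(C(C)=O)C(=O)OC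
A4 | direct plan | methyl 2-(hydroxyimino)tetracosanoate (E/Z mixture) | CCCCCCCCCCCCCCCCCCCCCCC(=NO)C(=O)OC
A5 | direct plan | vinyl acetate | C=COC(C)=O
A6 | direct plan | methyl 2-[(ethenyloxy)imino]tetracosanoate (E/Z mixture) | CCCCCCCCCCCCCCCCCCCCCCC(=NOC=C)C(=O)OC
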